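## Retrosynthetic overview

1. The target is the mono-reduced form of the C2-symmetric (6S,6'S)-ε,ε-carotene-3,3'-dione 11. Its two enone ends are equivalent, so a single trans-selective hydride reduction of either carbonyl gives the target.
2. 11 is cut at both ring–chain bonds (C6–C7 and C6'–C7', carotenoid numbering) into two molecules of racemic 4-bromoisophorone 2 and a C22 bis-alkenyl donor made from diyne 8. Bromide 2 is a vinylogous enolonium equivalent: the γ-carbon of isophorone, normally a donor (dienolate) carbon, is joined to a donor alkenyl–metal carbon. Both stereocentres are set here by an enantioconvergent Ni coupling.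
3. 8 is cut at C11=C12 and C11'=C12' into the C10 dialdehyde 5 and two C6 enynyl phosphonium units 4 (double Wittig).
4. 2 comes from isophorone 1 (allylic bromination); 4 comes from enynol 3.
5. No ring is formed: both six-membered rings are bought intact as isophorone.

Assumption: the target is read as (6S,3'S,6'S)-3'-hydroxy-ε,ε-caroten-3-one (3'-OH trans to the chain); 3 and 5 are taken as catalogue items; the sense of induction in step 4 is not predictable, so the ligand antipode is whichever gives 6S (both are sold), checked by CD.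

## Route

Step 1
Reactants: 1 isophorone (3,5,5-trimethylcyclohex-2-en-1-one)
Product: 2 racemic 4-bromo-3,5,5-trimethylcyclohex-2-en-1-one (4-bromoisophorone)
Conditions: NBS (1.05 equiv), AIBN (5 mol%), PhCF3, 85 °C, 2 h
Reagents that add atoms: N-bromosuccinimide, O=C1CCC(=O)N1Br
Why: Wohl–Ziegler allylic bromination; hydrogen abstraction at ring C4 gives the secondary, carbonyl-conjugated allyl radical, which takes bromine at the γ-carbon so that the enone is kept; the product is racemic, which does not matter because step 4 is enantioconvergent.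

Step 2
Reactants: 3 (2E)-3-methylpent-2-en-4-yn-1-ol
Product: 4 [(2E)-3-methylpent-2-en-4-yn-1-yl]triphenylphosphonium bromide
Conditions: PPh3·HBr (1.0 equiv), MeCN, 60 °C, 12 h; recrystallise (MeCN/EtOAc)
Reagents that add atoms: triphenylphosphine hydrobromide, [Br-].c1ccc(cc1)[PH+](c1ccccc1)c1ccccc1
Why: acid-mediated ionisation of the allylic alcohol and capture of the allyl cation by PPh3 at the unhindered primary terminus (standard phosphonium salt formation in carotenoid work); recrystallisation secures the 2E salt.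

Step 3
Reactants: 4 [(2E)-3-methylpent-2-en-4-yn-1-yl]triphenylphosphonium bromide (2.2 equiv); 5 (2E,4E,6E)-2,7-dimethylocta-2,4,6-trienedial
Product: 8 (3E,5E,7E,9E,11E,13E,15E)-3,7,12,16-tetramethyloctadeca-3,5,7,9,11,13,15-heptaene-1,17-diyne, via phosphonium ylide 6 (not isolated), via C16 pentaenynal 7 (not isolated)
Conditions: NaOMe (2.3 equiv), MeOH/CH2Cl2, 0 °C to rt, dark; then heptane, 90 °C, 3 h; crystallise
Reagents that add atoms: none
Why: two-fold Wittig olefination of the dialdehyde with a semi-stabilised dienynyl ylide; Z isomers at the two new disubstituted double bonds are sterically strained (11-cis type) and equilibrate thermally to the all-E polyene.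

Step 4
Reactants: 8 (3E,5E,7E,9E,11E,13E,15E)-3,7,12,16-tetramethyloctadeca-3,5,7,9,11,13,15-heptaene-1,17-diyne; 2 racemic 4-bromoisophorone (3.0 equiv)
Product: 11 (6S,6'S)-ε,ε-carotene-3,3'-dione, via bis(alkenylzirconocene chloride) 9 (not isolated), via mono-coupled alkenylzirconocene chloride 10 (not isolated)
Conditions: Cp2Zr(H)Cl (2.1 equiv), THF, rt, dark, 1 h; then rac-2, NiCl2(MeOCH2CH2OMe) (10 mol%), Ph-BOX [2,2'-(propane-2,2-diyl)bis(4-phenyl-4,5-dihydrooxazole)] (13 mol%, the enantiomer that gives 6S), DME/THF 1:1, 10 °C, 24 h, dark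
Reagents that add atoms: none
Why: Proposed new method: bromide 2 serves as a vinylogous enolonium (a4) equivalent of isophorone, so its C4 (carotenoid C6/C6'), normally the donor γ-carbon of the dienolate, is joined to the donor carbon of an E-alkenylzirconium formed by syn-hydrozirconation of each terminal alkyne; monovalent nickel abstracts bromine from either enantiomer of 2 to give the same planar oxapentadienyl radical, the bis(oxazoline)-bound divalent alkenylnickel (from Zr-to-Ni transmetalation of 9, then of 10) captures it on one face, and reductive elimination from trivalent nickel occurs at the γ-carbon because this restores the conjugated enone, which sets 6S and 6'S with retention of the E-alkene under non-basic conditions that do not epimerise the doubly allylic C–H; the closest known reaction types are the Ni/bis(oxazoline)-catalysed enantioconvergent alkenylation of racemic α-bromo ketones with alkenylzirconocenes, the γ-selective Ni-catalysed asymmetric Negishi coupling of racemic γ-chloro-α,β-unsaturated carbonyl compounds, and hydrozirconation–cross-coupling of conjugated polyenynes.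

Step 5
Reactants: 11 (6S,6'S)-ε,ε-carotene-3,3'-dione
Product: 13 (6S,3'S,6'S)-3'-hydroxy-ε,ε-caroten-3-one (target CNP0344065.1), via lithium alkoxide 12 (not isolated)
Conditions: LiBH(s-Bu)3 (1.0 equiv), THF, −78 °C, 1 h; AcOH (1.2 equiv), −78 °C to rt; chromatography (11 and diol recovered)
Reagents that add atoms: none
Why: 1,2-reduction of one of two C2-equivalent β,β-disubstituted enones, so only one constitutional mono-alcohol can form (statistical, about 45% at best per pass); in the half-chair with the polyene chain pseudoaxial the bulky hydride attacks equatorially, away from the axial C1 methyl, giving the pseudoaxial 3'-alcohol trans to the chain (3'S,6'S), the lutein-type relative configuration.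

## Compound list

1 | isophorone (3,5,5-trimethylcyclohex-2-en-1-one) | CC1=CC(=O)CC(C)(C)C1 | starting material
2 | racemic 4-bromo-3,5,5-trimethylcyclohex-2-en-1-one | CC1=CC(=O)CC(C)(C)C1Br | intermediate
3 | (2E)-3-methylpent-2-en-4-yn-1-ol | C#C/C(C)=C/CO | starting material
4 | [(2E)-3-methylpent-2-en-4-yn-1-yl]triphenylphosphonium bromide | C#C/C(C)=C/C[P+](c1ccccc1)(c1ccccc1)c1ccccc1.[Br-] | intermediate
5 | (2E,4E,6E)-2,7-dimethylocta-2,4,6-trienedial (C10 dialdehyde) | O=C/C(C)=C/C=C/C=C(C)/C=O | starting material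
6 | [(2E)-3-methylpent-2-en-4-yn-1-ylidene]triphenyl-λ5-phosphane (ylide of 4) | C#C/C(C)=C/C=P(c1ccccc1)(c1ccccc1)c1ccccc1 | intermediate (not isolated)
7 | (2E,4E,6E,8E,10E)-2,7,11-trimethyltrideca-2,4,6,8,10-pentaen-12-ynal (drawn 8E; formed as 8E/8Z mixture) | C#C/C(C)=C/C=C/C(C)=C/C=C/C=C(C)/C=O | intermediate (not isolated)
8 | (3E,5E,7E,9E,11E,13E,15E)-3,7,12,16-tetramethyloctadeca-3,5,7,9,11,13,15-heptaene-1,17-diyne | C#C/C(C)=C/C=C/C(C)=C/C=C/C=C(C)/C=C/C=C(C)/C#C | intermediate
9 | [(1E,3E,5E,7E,9E,11E,13E,15E,17E)-3,7,12,16-tetramethyloctadeca-1,3,5,7,9,11,13,15,17-nonaene-1,18-diyl]bis[Cp2Zr(Cl)] (Cp written σ-bonded in the SMILES) | Cl[Zr](C1C=CC=C1)(C1C=CC=C1)/C=C/C(C)=C/C=C/C(C)=C/C=C/C=C(C)/C=C/C=C(C)/C=C/[Zr](Cl)(C1C=CC=C1)C1C=CC=C1 | intermediate (not isolated)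
10 | Cp2Zr(Cl) all-E nonaenyl complex carrying one (1S)-2,6,6-trimethyl-4-oxocyclohex-2-en-1-yl end group (mono-coupled) | CC1=CC(=O)CC(C)(C)[C@@H]1/C=C/C(C)=C/C=C/C(C)=C/C=C/C=C(C)/C=C/C=C(C)/C=C/[Zr](Cl)(C1C=CC=C1)C1C=CC=C1 | intermediate (not isolated)
11 | (6S,6'S)-ε,ε-carotene-3,3'-dione (all-E) | CC1=CC(=O)CC(C)(C)[C@@H]1/C=C/C(C)=C/C=C/C(C)=C/C=C/C=C(C)/C=C/C=C(C)/C=C/[C@@H]1C(C)=CC(=O)CC1(C)C | intermediate
12 | lithium (6S,3'S,6'S)-3-oxo-ε,ε-caroten-3'-olate | CC1=CC(=O)CC(C)(C)[C@@H]1/C=C/C(C)=C/C=C/C(C)=C/C=C/C=C(C)/C=C/C=C(C)/C=C/[C@@H]1C(C)=C[C@@H]([O-])CC1(C)C.[Li+] | intermediate (not isolated)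
13 | (6S,3'S,6'S)-3'-hydroxy-ε,ε-caroten-3-one (all-E) | CC1=CC(=O)CC(C)(C)[C@@H]1/C=C/C(C)=C/C=C/C(C)=C/C=C/C=C(C)/C=C/C=C(C)/C=C/[C@@H]1C(C)=C[C@@H](O)CC1(C)C | target

## Step count and risks

Total steps: 5. Longest linear sequence: 4 steps (3 → 4 → 8 → 11 → 13).

**Step 4 (two-fold Ni coupling) is the most likely to fail.** The risks are α- instead of γ-coupling, or no coupling at all, at the neopentylic ring carbon; addition of the ring radical to the polyene; and formation of the meso (6R,6'S) diastereomer, which must be removed by crystallisation or HPLC. The fallback sets out from 2, 3 and 5 and comes back at 11. It runs the same polarity-reversed coupling only once, on a small dienyl donor with no polyene present, and closes the chain afterwards by olefination. Enynol 3 is silylated (TBSCl, imidazole) to tert-butyl(dimethyl){[(2E)-3-methylpent-2-en-4-yn-1-yl]oxy}silane F1. F1 is hydrozirconated with Cp2Zr(H)Cl to the dienylzirconocene chloride F2, which is coupled with rac-2 under the Ni/bis(oxazoline) conditions to the C15 silyl ether (4S)-4-[(1E,3E)-5-{[tert-butyl(dimethyl)silyl]oxy}-3-methylpenta-1,3-dien-1-yl]-3,5,5-trimethylcyclohex-2-en-1-one F3. PPh3·HBr in MeOH cleaves the silyl ether and gives the C15 phosphonium bromide {(2E,4E)-3-methyl-5-[(1S)-2,6,6-trimethyl-4-oxocyclohex-2-en-1-yl]penta-2,4-dien-1-yl}triphenylphosphonium bromide F4, which can be recrystallised to raise the ee. Its ylide F5, generated without added base by 1,2-epoxybutane in refluxing EtOH, olefinates 5 twice through the C25 keto aldehyde (6S)-3-oxo-12'-apo-ε-caroten-12'-al F6 to give 11. The price is one more step and an olefination after the base-sensitive stereocentre is in place.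

**Step 5 (mono-reduction) is second.** The risks are the statistical mixture and an insufficient trans:cis ratio at C3'. The fallback sets out from 11 and comes back at 13. Both carbonyls are reduced with excess LiBH(s-Bu)3 to (3S,6S,3'S,6'S)-ε,ε-carotene-3,3'-diol F7. This C2-symmetric diol is freed from cis epimers by crystallisation. One of its two equivalent allylic alcohols is then oxidised with activated MnO2 (CH2Cl2, rt; neutral, selective for 3-hydroxy-ε end groups) to give 13. Unreacted diol and over-oxidised 11 are recycled.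

**Step 3 (double Wittig to the sensitive C22 diyne) is third.** The risks are instability of the alkyne-bearing ylide under methoxide and losses on handling the polyene-diyne. The fallback sets out from 3 and 5 and comes back at 8, with the roles of the olefination partners reversed. Enynol 3 is oxidised with MnO2 to (2E)-3-methylpent-2-en-4-ynal F8. Dialdehyde 5 is reduced (NaBH4) to (2E,4E,6E)-2,7-dimethylocta-2,4,6-triene-1,8-diol F9, which PPh3·HBr converts to [(2E,4E,6E)-2,7-dimethylocta-2,4,6-triene-1,8-diyl]bis(triphenylphosphonium) dibromide F10. Its bis-ylide (2E,4E,6E)-2,7-dimethylocta-2,4,6-triene-1,8-diylidenebis(triphenyl-λ5-phosphane) F11, formed with NaOMe, olefinates two molecules of F8 through the mono-olefinated ylide [(2E,4E,6E,8E,10E)-2,7,11-trimethyltrideca-2,4,6,8,10-pentaen-12-yn-1-ylidene]triphenyl-λ5-phosphane F12. Thermal equilibration then gives 8.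

Further compounds
F1 | step 4 | tert-butyl(dimethyl){[(2E)-3-methylpent-2-en-4-yn-1-yl]oxy}silane | C#C/C(C)=C/CO[Si](C)(C)C(C)(C)C
F2 | step 4 | Cp2Zr(Cl)[(1E,3E)-5-{[tert-butyl(dimethyl)silyl]oxy}-3-methylpenta-1,3-dien-1-yl] (Cp written σ-bonded) | Cl[Zr](C1C=CC=C1)(C1C=CC=C1)/C=C/C(C)=C/CO[Si](C)(C)C(C)(C)C
F3 | step 4 | (4S)-4-[(1E,3E)-5-{[tert-butyl(dimethyl)silyl]oxy}-3-methylpenta-1,3-dien-1-yl]-3,5,5-trimethylcyclohex-2-en-1-one | CC1=CC(=O)CC(C)(C)[C@@H]1/C=C/C(C)=C/CO[Si](C)(C)C(C)(C)C
F4 | step 4 | {(2E,4E)-3-methyl-5-[(1S)-2,6,6-trimethyl-4-oxocyclohex-2-en-1-yl]penta-2,4-dien-1-yl}triphenylphosphonium bromide | CC1=CC(=O)CC(C)(C)[C@@H]1/C=C/C(C)=C/C[P+](c1ccccc1)(c1ccccc1)c1ccccc1.[Br-]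
F5 | step 4 | {(2E,4E)-3-methyl-5-[(1S)-2,6,6-trimethyl-4-oxocyclohex-2-en-1-yl]penta-2,4-dien-1-ylidene}triphenyl-λ5-phosphane | CC1=CC(=O)CC(C)(C)[C@@H]1/C=C/C(C)=C/C=P(c1ccccc1)(c1ccccc1)c1ccccc1
F6 | step 4 | (6S)-3-oxo-12'-apo-ε-caroten-12'-al | CC1=CC(=O)CC(C)(C)[C@@H]1/C=C/C(C)=C/C=C/C(C)=C/C=C/C=C(C)/C=O
F7 | step 5 | (3S,6S,3'S,6'S)-ε,ε-carotene-3,3'-diol | CC1=C[C@@H](O)CC(C)(C)[C@@H]1/C=C/C(C)=C/C=C/C(C)=C/C=C/C=C(C)/C=C/C=C(C)/C=C/[C@@H]1C(C)=C[C@@H](O)CC1(C)C
F8 | step 3 | (2E)-3-methylpent-2-en-4-ynal | C#C/C(C)=C/C=O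
F9 | step 3 | (2E,4E,6E)-2,7-dimethylocta-2,4,6-triene-1,8-diol | OC/C(C)=C/C=C/C=C(C)/CO
F10 | step 3 | [(2E,4E,6E)-2,7-dimethylocta-2,4,6-triene-1,8-diyl]bis(triphenylphosphonium) dibromide | c1ccccc1[P+](c1ccccc1)(c1ccccc1)C/C(C)=C/C=C/C=C(C)/C[P+](c1ccccc1)(c1ccccc1)c1ccccc1.[Br-].[Br-]
F11 | step 3 | (2E,4E,6E)-2,7-dimethylocta-2,4,6-triene-1,8-diylidenebis(triphenyl-λ5-phosphane) | c1ccccc1P(c1ccccc1)(c1ccccc1)=C/C(C)=C/C=C/C=C(C)/C=P(c1ccccc1)(c1ccccc1)c1ccccc1
F12 | step 3 | [(2E,4E,6E,8E,10E)-2,7,11-trimethyltrideca-2,4,6,8,10-pentaen-12-yn-1-ylidene]triphenyl-λ5-phosphane | C#C/C(C)=C/C=C/C(C)=C/C=C/C=C(C)/C=P(c1ccccc1)(c1ccccc1)c1ccccc1
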